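## Structural features

The target is built from two cyclohexene rings, A and B, each numbered C1(methyl)=C2, C3, C4, C5, C6, with three contiguous stereocentres: C3 carries a linker aryl group, C4 an acyl group and C5 a 2,4-dihydroxyphenyl group. The linker aryl of each ring (ArA on ring A, ArB on ring B) is a 4,6-dihydroxy-1,3-phenylene whose second carbon substituent is the ketone carbonyl on C4 of the other ring, so the halves are joined head to tail through two aryl ketones into a twelve-membered [3.3]metacyclophane. The halves are constitutionally identical and share the configuration at C3 and C5; they differ only at C4, where the acyl group is cis to the C3 aryl and trans to the C5 aryl in ring A, but trans to the C3 aryl and cis to the C5 aryl in ring B. Both C4 centres are alpha to a 2-hydroxyaryl ketone and can epimerise, and the ring B arrangement, with the acyl group syn to the neighbouring C5 aryl, is expected to be the less stable one, so it has to be made and kept under kinetic control. Further fragile elements are the eight phenols, the trisubstituted alkenes next to ortho-hydroxyaryl groups (acid can cause chroman formation and alkene migration) and the C3–aryl bonds, which are both allylic and benzylic. The real difficulty is to differentiate C4 in two otherwise identical halves, to join two hindered secondary acyl carbons to resorcinol carbons, and to close the twelve-membered ring without disturbing C4. The key step exploits ring A: the C4 carboxyl carbon, C4, C3, the ArA carbon bonded to C3, the adjacent ArA carbon and its phenolic oxygen can form a six-membered lactone only when ArA and the acyl group are cis, so an aryl ester at C4 delivers ArA to C3 of the C1–C2–C3 allyl cation on its own face.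

## Logic of the disconnections

25 from 24: seven O–Si bonds are cut last. All phenols except the one released in the ring closure travel as silyl ethers; the demand is a deprotection that is neither acidic nor strongly basic.

24 from 23: the ArB–C(=O) bond of the ketone on ring A C4 is cut, opening the twelve-membered ring to a ring A lactone and an ArB boronate in one molecule. The lactone is already present from the key step and serves as acyl donor and phenol mask, so no separate activation is needed. The demand is C(acyl)–O activation at high dilution without epimerising C4 of ring B.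

23 from 22: the C–B bond is traced back to C–Br. The bromide is carried until all chemistry that is incompatible with a boronate has been done.

22 from 21 and 19: the ArA–C(=O) bond of the ketone on ring B C4 is cut into a thioester and an arylboronic acid. This divides the molecule into its two halves; the demand is a neutral acyl coupling that leaves the lactone of 21, the bromide of 19 and the labile C4 of ring B untouched.

21 from 12: again C–B from C–Br.

19 from 18, and 18 from 17 and 3: the ring B C3–ArB bond is cut to an allyl cation precursor and a resorcinol. The forward step must attack C3 rather than C1 and enter on the face opposite to the C4 acyl group.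

17 from 15, 15 from 13, 13 from 11: the C4–H bond of ring B is taken back to a conjugated trienolate, the C3=C4 bond to a beta-hydroxy thioester, and the C–S bond to an aryl ester. Ring B keeps only C5 from 11, so both halves descend from a single enantioselective step; the demand is a face-selective kinetic protonation at C4.

12 from 11 (key step): the ring A C3–ArA bond is cut, leaving the aryl ester as tether. The forward step must form this bond cis to the acyl group and at C3.

11 from 7 and 9: the C3–C4 and C5–C6 bonds are cut in a [4+2] sense. This sets the trans C4/C5 pair from the alkene geometry and needs a chiral catalyst for the absolute configuration.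

7 from 2 and 6, 6 from 5, 5 from 3 and 4, 2 from 1, 9 from 8: the cinnamate C=C bond is cut by olefination and the remaining cuts are ester, silyl ether and silyl enol ether bonds back to commercial materials. The only demand is regioselective acylation of the less hindered hydroxyl of 3.

## Other disconnections considered

Alternative 1: The cut is the bond between ArA and the ketone carbon on ring B C4. In the forward step the seco compound A1, in which ring B is held as a cis-fused lactone between its C4 carboxyl and the ortho oxygen of its C5 aryl group and ArA carries a pinacol boronate, would be treated with a zerovalent palladium N-heterocyclic carbene catalyst and base. Insertion into the lactone C(acyl)–O bond, intramolecular transmetalation and reductive elimination would close the twelve-membered ring and give A2 with that ortho phenol free.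
- In its favour: the lactone locks the labile C4 of ring B until the last C–C bond is made, and no extra activation or protection is needed.
- Against it here: ring B must first be obtained as a cis-fused lactone with a trans C3 aryl group, which calls for a coumarin-type (Z-cinnamate) dienophile of low reactivity. The earlier intermolecular acyl coupling must also distinguish two aryl ester lactones and avoid the aryl bromide.
- Comparison: mechanistically it is the same reaction class as step 16 of the chosen plan, applied to the other lactone, and it is equal in step count for the closure. It is the better of the two in protecting ring B C4, because in the chosen plan that centre is an open ketone during the base-mediated closure. It is the weaker in access to its precursor, since the chosen plan sets the cis C4/C5 relation by a protonation and uses the lactone that the key step already provides.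

Alternative 2: The cut is the ring B C4–C5 bond, traced back to a seven-membered ring. In the forward step the alkoxide of the cis-bromohydrin A3 would undergo a semipinacol shift: C5 migrates from the carbinol carbon to C4 with loss of bromide, contracting the ring to the cyclohexene and revealing the aryl ketone A4.
- In its favour: the shift is stereospecific (inversion at C4, retention at C5), so the trans C3/C4 and cis C4/C5 relations follow from the bromohydrin geometry; ketone and stereocentre are formed together. On predictability of the C4 configuration this is the better of the two plans, since step 10 of the chosen plan depends on a face-selective protonation.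
- Against it here: a cycloheptene with four contiguous stereocentres, including a tertiary carbinol and a secondary bromide, must be made as a single enantiomer. Aryl migration, epoxide formation and elimination compete with ring-carbon migration.
- Comparison: the product A4 still has to be joined to ring A, and its silyl-protected phenol could serve as the tether for the chosen key step, so the two ideas are compatible. In step economy the alternative is clearly longer than the four steps that lead from 11 to 19.

Alternative 3: The cut is the ArB–C(=O) bond of the ketone on ring A C4, traced back to an aryl ester. In the forward step irradiation of the fourteen-membered macrolactone A5 would cleave the acyl–oxygen bond homolytically, the radical pair would recombine at the ortho carbon, and tautomerisation would give the twelve-membered diketone A6 with both ketone-flanking phenols free (photo-Fries ring contraction).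
- In its favour: closing a ring by ester formation is easier than by C–C bond formation. The step needs no metal and no base, so on avoiding enolate epimerisation at C4 it is the equal or the better of step 16, and it frees exactly the phenol that flanks the new ketone.
- Against it here: the aryl ketone already present and the electron-rich arenes absorb in the same region. Recombination can also occur at the other ortho carbon, between the two oxygens. Escape from the solvent cage would give the phenol and, after decarbonylation of the secondary acyl radical, loss of ring A C4.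
- Comparison: the mechanism is a radical pair instead of an acylpalladium species. Step economy is similar, since ester formation and irradiation replace borylation and coupling. The chosen plan is preferred because its chemoselectivity rests on functional groups rather than on light absorption.

Key step: step 7

Conventions: each cyclohexene is drawn flat with C1 (methyl-bearing) at the top and C1 to C6 running clockwise; β means above the plane, α below. TBS = tert-butyldimethylsilyl, TBSO = its ether.

Assumption: the (R)-configured boron catalyst of step 6 is taken to give the enantiomer drawn for 11; if the opposite sense of induction is found, its mirror image is used.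

## Route

Step 1
Reactants: 1 2,4-dihydroxybenzaldehyde
Product: 2 2,4-bis(TBSO)benzaldehyde
Conditions: TBSCl (2.4 equiv), imidazole, DMF, rt
Reagents that add atoms: tert-butyldimethylsilyl chloride, CC(C)(C)[Si](C)(C)Cl
Why: Standard silylation of phenols; silyl ethers are used for all spectator phenols because they bind Lewis acids weakly, their hindered oxygen atoms should not capture an allyl cation, and they can all be removed at the end with buffered fluoride.

Step 2
Reactants: 3 4-bromoresorcinol; 4 diethylphosphonoacetic acid
Product: 5 4-bromo-3-hydroxyphenyl 2-(diethoxyphosphoryl)acetate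
Conditions: EDC·HCl (1.05 equiv), DMAP (5 mol%), CH2Cl2, −10 °C, acid as limiting reagent
Reagents that add atoms: none
Why: Carbodiimide esterification; the hydroxyl para to bromine is the less hindered and more nucleophilic one, so acylating first and silylating second should place the ester and the silyl ether where the later steps need them.

Step 3
Reactants: 5 4-bromo-3-hydroxyphenyl 2-(diethoxyphosphoryl)acetate
Product: 6 4-bromo-3-(TBSO)phenyl 2-(diethoxyphosphoryl)acetate
Conditions: TBSOTf, 2,6-lutidine, CH2Cl2, −78 °C
Reagents that add atoms: tert-butyldimethylsilyl triflate, CC(C)(C)[Si](C)(C)OS(=O)(=O)C(F)(F)F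
Why: Silylation of the hindered phenol with a silyl triflate and a non-nucleophilic base, which avoids acyl transfer from the aryl ester; this silyloxy group later activates the ring carbon para to it in step 7.

Step 4
Reactants: 2 2,4-bis(TBSO)benzaldehyde; 6 4-bromo-3-(TBSO)phenyl 2-(diethoxyphosphoryl)acetate
Product: 7 4-bromo-3-(TBSO)phenyl (E)-3-[2,4-bis(TBSO)phenyl]prop-2-enoate
Conditions: LiCl, iPr2NEt, MeCN, rt
Reagents that add atoms: none
Why: Horner–Wadsworth–Emmons olefination with a stabilised phosphonate under mild amine/LiCl conditions, E-selective; it gives the aryl cinnamate directly, so no hydrolysis or hot amine threatens the aryl silyl ethers.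

Step 5
Reactants: 8 3-methylbut-2-enal
Product: 9 (E)-3-methyl-1-(trimethylsilyloxy)buta-1,3-diene
Conditions: Me3SiCl, Et3N, ZnCl2 (3 mol%), toluene, 40 °C; distillation
Reagents that add atoms: chlorotrimethylsilane, C[Si](C)(C)Cl
Why: Soft enolisation of the enal at the gamma-methyl group and O-silylation give the silyl dienol ether, with the E geometry of the enol double bond expected.

Step 6
Reactants: 7 4-bromo-3-(TBSO)phenyl (E)-3-[2,4-bis(TBSO)phenyl]prop-2-enoate; 9 (E)-3-methyl-1-(trimethylsilyloxy)buta-1,3-diene
Product: 11 4-bromo-3-(TBSO)phenyl 5α-[2,4-bis(TBSO)phenyl]-3β-hydroxy-1-methylcyclohex-1-ene-4β-carboxylate, via trimethylsilyl ether 10 (not isolated)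
Conditions: (R)-3,3-diphenyl-1-(o-tolyl)tetrahydro-1H,3H-pyrrolo[1,2-c][1,3,2]oxazaborole activated with HNTf2 (20 mol%), 9 (3 equiv), CH2Cl2, −40 to −20 °C; then citric acid, MeOH, 0 °C
Reagents that add atoms: none
Why: Lewis-acid-catalysed Diels–Alder reaction: the oxygen at the diene terminus and the 3-methyl group both direct C3–O next to the ester carbon, the E alkene of 7 is transferred suprafacially to the trans C4/C5 pair, and the chiral boron cation on the ester carbonyl should block one face and set C4 and C5 absolutely; C3 (endo expected) is immaterial because it is ionised in step 7 and removed in step 9, and citric acid in methanol cleaves only the alkyl trimethylsilyl ether.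

Step 7
Reactants: 11 4-bromo-3-(TBSO)phenyl 5α-[2,4-bis(TBSO)phenyl]-3β-hydroxy-1-methylcyclohex-1-ene-4β-carboxylate
Product: 12 cis-fused ring A lactone of 3β-[5-bromo-2-hydroxy-4-(TBSO)phenyl]-5α-[2,4-bis(TBSO)phenyl]-1-methylcyclohex-1-ene-4β-carboxylic acid
Conditions: Sc(OTf)3 (10 mol%), 4 Å molecular sieves, CH2Cl2 (0.005 M), 0 °C
Reagents that add atoms: none
Why: The trivalent scandium triflate ionises the secondary allylic alcohol to the methyl-stabilised C1–C2–C3 allyl cation, so either C3 epimer of 11 should converge. The arene of the C4 ester attacks C3 through the carbon ortho to the ester oxygen and para to the silyloxy group, and proton loss restores aromaticity, which makes this an intramolecular Friedel–Crafts allylation. The closest known reaction types are the acid-mediated Friedel–Crafts allylation of resorcinol derivatives by cyclic allylic alcohols and the acid-mediated cyclisation of aryl cinnamates to 3,4-dihydrocoumarins. The six-membered lactone closes in a 6-exo sense with respect to the allyl unit, with C3 inside the new ring and C1 and C2 outside. The new stereocentre C3 is controlled by the tether: the ester sits on the β face of C4 and can reach C3 only on that face, so ArA and the acyl group become cis and the C5 aryl, trans to the ester, ends trans to ArA. The step needs attack at C3 rather than C1 (the tether cannot reach C1), ring closure rather than loss of the C4 proton to the conjugated dienoate or intermolecular attack by the electron-rich C5 aryl ring (high dilution, hindered weakly donating silyl ethers, non-basic counter-ion), and no acid-induced alkene migration (catalytic Lewis acid, low temperature, short contact). The bromide is a spectator that marks the carbon of the later ketone.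

Step 8
Reactants: 11 4-bromo-3-(TBSO)phenyl 5α-[2,4-bis(TBSO)phenyl]-3β-hydroxy-1-methylcyclohex-1-ene-4β-carboxylate
Product: 13 S-ethyl 5α-[2,4-bis(TBSO)phenyl]-3β-hydroxy-1-methylcyclohex-1-ene-4β-carbothioate
Conditions: AlMe3 and EtSH (3 equiv each, premixed in CH2Cl2, 0 °C), then 11, 0 °C to rt; aqueous Rochelle salt work-up
Reagents that add atoms: ethanethiol, CCS
Why: Aluminium thiolate transesterification of the aryl ester, the most electrophilic carbonyl present; the aluminium alkoxide at C3 is inert and the aryl silyl ethers are untouched; the thioester is the neutral acyl donor for step 14 and acidifies C4 for steps 9 and 10.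

Step 9
Reactants: 13 S-ethyl 5α-[2,4-bis(TBSO)phenyl]-3β-hydroxy-1-methylcyclohex-1-ene-4β-carbothioate
Product: 15 S-ethyl 5α-[2,4-bis(TBSO)phenyl]-1-methylcyclohexa-1,3-diene-4-carbothioate, via mesylate 14 (not isolated)
Conditions: MsCl, Et3N (3 equiv), CH2Cl2, 0 °C to rt
Reagents that add atoms: none
Why: Mesylation and E1cB elimination across C3–C4 (acidic thioester alpha-hydrogen, allylic leaving group) give the conjugated dienyl thioester; the C3 and C4 centres of 13 are erased on purpose, and only C5, which is never part of an enolate, is carried on.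

Step 10
Reactants: 15 S-ethyl 5α-[2,4-bis(TBSO)phenyl]-1-methylcyclohexa-1,3-diene-4-carbothioate
Product: 17 S-ethyl 5α-[2,4-bis(TBSO)phenyl]-1-methylcyclohexa-1(6),2-diene-4α-carbothioate, via potassium trienolate 16 (not isolated)
Conditions: KN(SiMe3)2 (1.15 equiv), THF/DMPU, −78 °C; then transfer into AcOH (5 equiv) in THF, −78 °C
Reagents that add atoms: none
Why: Deprotonation at the far end of the dienyl thioester gives the fully conjugated trienolate, and kinetic protonation of extended enolates occurs at the alpha-carbon (deconjugative protonation); allylic 1,3-strain with the exocyclic enolate should force the C5 aryl pseudoaxial, so the proton enters C4 on the opposite (β) face and the thioester ends α, cis to the C5 aryl, which is the less stable relation needed in ring B; the diene may sit in the ring or be exocyclic, and either position leads to the same cation in step 11.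

Step 11
Reactants: 17 S-ethyl 5α-[2,4-bis(TBSO)phenyl]-1-methylcyclohexa-1(6),2-diene-4α-carbothioate; 3 4-bromoresorcinol
Product: 18 S-ethyl 3β-(5-bromo-2,4-dihydroxyphenyl)-5α-[2,4-bis(TBSO)phenyl]-1-methylcyclohex-1-ene-4α-carbothioate
Conditions: (±)-camphor-10-sulfonic acid (20 mol%), 3 (3 equiv), CH2Cl2/(CF3)2CHOH 4:1, 0 °C
Reagents that add atoms: none
Why: Brønsted-acid hydroarylation of a 1,3-diene: protonation at C6 gives the same kind of C1–C2–C3 allyl cation as in step 7, which the resorcinol attacks at the secondary terminus C3 through its carbon para to one hydroxyl and ortho to the other (bromine blocks the alternative), as in known couplings of resorcinols with cyclic terpene cations; the C4 thioester and the C5 aryl both lie on the α face, so the arene should enter on the β face, trans to the acyl group, which sets C3.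

Step 12
Reactants: 18 S-ethyl 3β-(5-bromo-2,4-dihydroxyphenyl)-5α-[2,4-bis(TBSO)phenyl]-1-methylcyclohex-1-ene-4α-carbothioate
Product: 19 S-ethyl 3β-[5-bromo-2,4-bis(TBSO)phenyl]-5α-[2,4-bis(TBSO)phenyl]-1-methylcyclohex-1-ene-4α-carbothioate
Conditions: TBSOTf (2.5 equiv), 2,6-lutidine, CH2Cl2, −78 to 0 °C
Reagents that add atoms: tert-butyldimethylsilyl triflate, CC(C)(C)[Si](C)(C)OS(=O)(=O)C(F)(F)F
Why: Silylation of the two new phenols prevents O-acylation in the couplings and acid-induced addition of the ortho phenol to the ring alkene; the non-nucleophilic base leaves the thioester and its alpha-centre alone.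

Step 13
Reactants: 12 cis-fused ring A lactone of 3β-[5-bromo-2-hydroxy-4-(TBSO)phenyl]-5α-[2,4-bis(TBSO)phenyl]-1-methylcyclohex-1-ene-4β-carboxylic acid
Product: 21 boronic acid of 12 with B(OH)2 in place of bromine, via pinacol boronate 20 (not isolated)
Conditions: Pd(dppf)Cl2 (5 mol%), B2pin2, KOAc, 1,4-dioxane, 80 °C; then NaIO4, NH4OAc, acetone/H2O, rt
Reagents that add atoms: bis(pinacolato)diboron, CC1(C)OB(OC1(C)C)B1OC(C)(C)C(C)(C)O1; water, O
Why: Miyaura borylation (oxidative addition of zerovalent palladium into C–Br, acetate-assisted transmetalation from the diboron) tolerates the lactone because phosphine-ligated palladium does not insert into aryl ester C–O bonds; periodate cleavage of the pinacol unit gives the free boronic acid needed for the base-free coupling.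

Step 14
Reactants: 21 boronic acid of 12 with B(OH)2 in place of bromine; 19 S-ethyl 3β-[5-bromo-2,4-bis(TBSO)phenyl]-5α-[2,4-bis(TBSO)phenyl]-1-methylcyclohex-1-ene-4α-carbothioate
Product: 22 lactone 12 bearing in place of bromine the ring B acyl group {3β-[5-bromo-2,4-bis(TBSO)phenyl]-5α-[2,4-bis(TBSO)phenyl]-1-methylcyclohex-1-en-4α-yl}carbonyl
Conditions: Pd2(dba)3 (5 mol%), P(2-furyl)3 (20 mol%), CuO2C(2-thienyl) (CuTC, monovalent copper, 1.6 equiv), THF, 45 °C
Reagents that add atoms: none
Why: Liebeskind–Srogl coupling: zerovalent palladium inserts into the thioester C–S bond, the copper carboxylate takes up the thiolate and activates boron so that transmetalation needs no base, and reductive elimination gives the ketone; the lactone, the aryl bromide and the epimerisable C4 of ring B should be untouched under these neutral conditions.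

Step 15
Reactants: 22 lactone 12 bearing in place of bromine the ring B acyl group {3β-[5-bromo-2,4-bis(TBSO)phenyl]-5α-[2,4-bis(TBSO)phenyl]-1-methylcyclohex-1-en-4α-yl}carbonyl
Product: 23 pinacol boronate of 22 with the boronate in place of the ArB bromine
Conditions: Pd(dppf)Cl2 (5 mol%), B2pin2, KOAc, 1,4-dioxane, 80 °C
Reagents that add atoms: bis(pinacolato)diboron, CC1(C)OB(OC1(C)C)B1OC(C)(C)C(C)(C)O1
Why: Second Miyaura borylation, now at the ArB bromide; acetate is too weak a base to enolise the hindered ketone and the lactone again survives.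

Step 16
Reactants: 23 pinacol boronate of 22 with the boronate in place of the ArB bromine
Product: 24 heptakis(TBS) ether of 25 in which the ArA hydroxyl ortho to ring A C3 is free
Conditions: [Pd(IPr)(cinnamyl)Cl] (15 mol%; IPr = 1,3-bis(2,6-diisopropylphenyl)imidazol-2-ylidene), K3PO4 (3 equiv), H2O (10 equiv), THF, 0.002 M by slow addition, 50 °C
Reagents that add atoms: none
Why: Proposed new method: a zerovalent palladium N-heterocyclic carbene complex, formed in situ from the divalent precatalyst, should insert into the C(acyl)–O bond of the ring A lactone (an aryl ester held in the reactive E conformation), the acylpalladium aryloxide should undergo phosphate-assisted transmetalation with the ArB boronate of the same molecule, and reductive elimination should forge the ArB–C(=O) bond, closing the twelve-membered ring and releasing the ArA phenol; the closest known reaction type is the intermolecular Suzuki–Miyaura acyl coupling of acyclic aryl esters with palladium N-heterocyclic carbene catalysts, here extended to a lactone and to ring closure; no stereocentre is formed.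

Step 17
Reactants: 24 heptakis(TBS) ether of 25 in which the ArA hydroxyl ortho to ring A C3 is free
Product: 25 target CNP0244682.3
Conditions: Bu4NF/AcOH (1:1, 10 equiv), THF, 0 °C to rt
Reagents that add atoms: none
Why: Fluoride cleavage of the seven aryl silyl ethers, buffered with acetic acid so that neither phenoxide basicity (epimerisation at C4 of ring B) nor protic acid (chroman formation, alkene migration) is present.

## Compound list

1 | 2,4-dihydroxybenzaldehyde | O=Cc1ccc(O)cc1O | starting material
2 | 2,4-bis(TBSO)benzaldehyde | O=Cc1ccc(O[Si](C)(C)C(C)(C)C)cc1O[Si](C)(C)C(C)(C)C | intermediate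
3 | 4-bromoresorcinol | Oc1ccc(Br)c(O)c1 | starting material
4 | diethylphosphonoacetic acid | CCOP(=O)(CC(=O)O)OCC | starting material
5 | 4-bromo-3-hydroxyphenyl 2-(diethoxyphosphoryl)acetate | CCOP(=O)(CC(=O)Oc1ccc(Br)c(O)c1)OCC | intermediate
6 | 4-bromo-3-(TBSO)phenyl 2-(diethoxyphosphoryl)acetate | CCOP(=O)(CC(=O)Oc1ccc(Br)c(O[Si](C)(C)C(C)(C)C)c1)OCC | intermediate
7 | 4-bromo-3-(TBSO)phenyl (E)-3-[2,4-bis(TBSO)phenyl]prop-2-enoate | O=C(/C=C/c1ccc(O[Si](C)(C)C(C)(C)C)cc1O[Si](C)(C)C(C)(C)C)Oc1ccc(Br)c(O[Si](C)(C)C(C)(C)C)c1 | intermediate
8 | 3-methylbut-2-enal | CC(C)=CC=O | starting material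
9 | (E)-3-methyl-1-(trimethylsilyloxy)buta-1,3-diene | C=C(C)/C=C/O[Si](C)(C)C | intermediate
10 | 4-bromo-3-(TBSO)phenyl 5α-[2,4-bis(TBSO)phenyl]-1-methyl-3β-(trimethylsilyloxy)cyclohex-1-ene-4β-carboxylate | CC1=C[C@@H](O[Si](C)(C)C)[C@@H](C(=O)Oc2ccc(Br)c(O[Si](C)(C)C(C)(C)C)c2)[C@H](c2ccc(O[Si](C)(C)C(C)(C)C)cc2O[Si](C)(C)C(C)(C)C)C1 | intermediate
11 | 4-bromo-3-(TBSO)phenyl 5α-[2,4-bis(TBSO)phenyl]-3β-hydroxy-1-methylcyclohex-1-ene-4β-carboxylate | CC1=C[C@@H](O)[C@@H](C(=O)Oc2ccc(Br)c(O[Si](C)(C)C(C)(C)C)c2)[C@H](c2ccc(O[Si](C)(C)C(C)(C)C)cc2O[Si](C)(C)C(C)(C)C)C1 | intermediate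
12 | cis-fused ring A lactone of 3β-[5-bromo-2-hydroxy-4-(TBSO)phenyl]-5α-[2,4-bis(TBSO)phenyl]-1-methylcyclohex-1-ene-4β-carboxylic acid | CC1=C[C@H]2c3cc(Br)c(O[Si](C)(C)C(C)(C)C)cc3OC(=O)[C@H]2[C@H](c2ccc(O[Si](C)(C)C(C)(C)C)cc2O[Si](C)(C)C(C)(C)C)C1 | intermediate
13 | S-ethyl 5α-[2,4-bis(TBSO)phenyl]-3β-hydroxy-1-methylcyclohex-1-ene-4β-carbothioate | CC1=C[C@@H](O)[C@@H](C(=O)SCC)[C@H](c2ccc(O[Si](C)(C)C(C)(C)C)cc2O[Si](C)(C)C(C)(C)C)C1 | intermediate
14 | S-ethyl 5α-[2,4-bis(TBSO)phenyl]-3β-(methanesulfonyloxy)-1-methylcyclohex-1-ene-4β-carbothioate | CC1=C[C@@H](OS(C)(=O)=O)[C@@H](C(=O)SCC)[C@H](c2ccc(O[Si](C)(C)C(C)(C)C)cc2O[Si](C)(C)C(C)(C)C)C1 | intermediate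
15 | S-ethyl 5α-[2,4-bis(TBSO)phenyl]-1-methylcyclohexa-1,3-diene-4-carbothioate | CC1=CC=C(C(=O)SCC)[C@H](c2ccc(O[Si](C)(C)C(C)(C)C)cc2O[Si](C)(C)C(C)(C)C)C1 | intermediate
16 | potassium trienolate of 15 (deprotonated at C6; enolate carbon exocyclic to C4) | CCSC([O-])=C1C=CC(C)=C[C@H]1c1ccc(O[Si](C)(C)C(C)(C)C)cc1O[Si](C)(C)C(C)(C)C.[K+] | intermediate
17 | S-ethyl 5α-[2,4-bis(TBSO)phenyl]-1-methylcyclohexa-1(6),2-diene-4α-carbothioate | CC1=C[C@@H](c2ccc(O[Si](C)(C)C(C)(C)C)cc2O[Si](C)(C)C(C)(C)C)[C@@H](C(=O)SCC)C=C1 | intermediate
18 | S-ethyl 3β-(5-bromo-2,4-dihydroxyphenyl)-5α-[2,4-bis(TBSO)phenyl]-1-methylcyclohex-1-ene-4α-carbothioate | CC1=C[C@@H](c2cc(Br)c(O)cc2O)[C@H](C(=O)SCC)[C@H](c2ccc(O[Si](C)(C)C(C)(C)C)cc2O[Si](C)(C)C(C)(C)C)C1 | intermediate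
19 | S-ethyl 3β-[5-bromo-2,4-bis(TBSO)phenyl]-5α-[2,4-bis(TBSO)phenyl]-1-methylcyclohex-1-ene-4α-carbothioate | CC1=C[C@@H](c2cc(Br)c(O[Si](C)(C)C(C)(C)C)cc2O[Si](C)(C)C(C)(C)C)[C@H](C(=O)SCC)[C@H](c2ccc(O[Si](C)(C)C(C)(C)C)cc2O[Si](C)(C)C(C)(C)C)C1 | intermediate
20 | pinacol boronate of 12 (boronate in place of bromine) | CC1=C[C@H]2c3cc(B4OC(C)(C)C(C)(C)O4)c(O[Si](C)(C)C(C)(C)C)cc3OC(=O)[C@H]2[C@H](c2ccc(O[Si](C)(C)C(C)(C)C)cc2O[Si](C)(C)C(C)(C)C)C1 | intermediate
21 | boronic acid of 12 (B(OH)2 in place of bromine) | CC1=C[C@H]2c3cc(B(O)O)c(O[Si](C)(C)C(C)(C)C)cc3OC(=O)[C@H]2[C@H](c2ccc(O[Si](C)(C)C(C)(C)C)cc2O[Si](C)(C)C(C)(C)C)C1 | intermediate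
22 | lactone 12 bearing in place of bromine the ring B acyl group {3β-[5-bromo-2,4-bis(TBSO)phenyl]-5α-[2,4-bis(TBSO)phenyl]-1-methylcyclohex-1-en-4α-yl}carbonyl | CC1=C[C@H]2c3cc(C(=O)[C@H]4[C@@H](C=C(C)C[C@H]4c4ccc(O[Si](C)(C)C(C)(C)C)cc4O[Si](C)(C)C(C)(C)C)c4cc(Br)c(O[Si](C)(C)C(C)(C)C)cc4O[Si](C)(C)C(C)(C)C)c(O[Si](C)(C)C(C)(C)C)cc3OC(=O)[C@H]2[C@H](c2ccc(O[Si](C)(C)C(C)(C)C)cc2O[Si](C)(C)C(C)(C)C)C1 | intermediate
23 | pinacol boronate of 22 (boronate in place of the ArB bromine) | CC1=C[C@H]2c3cc(C(=O)[C@H]4[C@@H](C=C(C)C[C@H]4c4ccc(O[Si](C)(C)C(C)(C)C)cc4O[Si](C)(C)C(C)(C)C)c4cc(B5OC(C)(C)C(C)(C)O5)c(O[Si](C)(C)C(C)(C)C)cc4O[Si](C)(C)C(C)(C)C)c(O[Si](C)(C)C(C)(C)C)cc3OC(=O)[C@H]2[C@H](c2ccc(O[Si](C)(C)C(C)(C)C)cc2O[Si](C)(C)C(C)(C)C)C1 | intermediate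
24 | heptakis(TBS) ether of 25 with the ArA hydroxyl ortho to ring A C3 free | CC1=C[C@H]2c3cc(c(O[Si](C)(C)C(C)(C)C)cc3O)C(=O)[C@H]3[C@@H](C=C(C)C[C@H]3c3ccc(O[Si](C)(C)C(C)(C)C)cc3O[Si](C)(C)C(C)(C)C)c3cc(c(O[Si](C)(C)C(C)(C)C)cc3O[Si](C)(C)C(C)(C)C)C(=O)[C@H]2[C@H](c2ccc(O[Si](C)(C)C(C)(C)C)cc2O[Si](C)(C)C(C)(C)C)C1 | intermediate
25 | CNP0244682.3 (ring A: 3β-ArA, 4β-acyl, 5α-aryl; ring B: 3β-ArB, 4α-acyl, 5α-aryl) | CC1=C[C@H]2c3cc(c(O)cc3O)C(=O)[C@H]3[C@@H](C=C(C)C[C@H]3c3ccc(O)cc3O)c3cc(c(O)cc3O)C(=O)[C@H]2[C@H](c2ccc(O)cc2O)C1 | target

## Step count and least certain steps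

Total step count: 17. Longest linear sequence: 13 steps (steps 2, 3, 4, 6, 8, 9, 10, 11, 12, 14, 15, 16, 17, from 3).

Step 16 (ring closure, proposed method). Most likely to go wrong: insertion of palladium into the C–O bond of an electron-rich aryl ester may be slow, so that protodeboronation and intermolecular coupling overtake ring closure; prolonged contact with phosphate may epimerise C4 of ring B through the ketone enolate and strip aryl silyl ethers. Fallback with known chemistry, setting out from 23 and rejoining the route at 25: the lactone of 23 is opened with AlMe3/EtSH and the liberated phenol is silylated in the same flask (TBSOTf, 2,6-lutidine) to give the thioester pinacol boronate F1; NaIO4/NH4OAc converts it into the boronic acid F2; an intramolecular Liebeskind–Srogl coupling (Pd2(dba)3, P(2-furyl)3, CuTC, THF, 0.002 M, no base) closes the ring to the octakis(TBS) ether F3, which the conditions of step 17 convert into 25.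

Step 7 (key step). Most likely to go wrong: loss of the C4 proton from the allyl cation to the conjugated dienoate, intermolecular alkylation of the C5 aryl ring of a second molecule, acid-induced migration of the ring alkene, or slow ring closure because the ester must adopt its less favoured conformation and the silyloxy arene is only moderately nucleophilic. Fallback, setting out from 11 and rejoining at 12: 11 is converted with Cl3CCN and catalytic DBU into the allylic trichloroacetimidate F4, which is ionised with catalytic Me3SiOTf at −78 °C in CH2Cl2; the better leaving group allows a temperature at which proton loss and alkene migration are slow, and the same tethered ring closure gives 12.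

Step 6 (cycloaddition). Most likely to go wrong: sluggish reaction and poor facial selectivity, because the beta-aryl acrylate is electron-rich and binds the catalyst through a single carbonyl, together with acid-induced loss of the silyl dienol ether. Fallback, setting out from 7 and 9 and rejoining at 11: uncatalysed cycloaddition in toluene at 130 °C (sealed tube, radical inhibitor) followed by the same methanolysis gives 11 as a racemate with its enantiomer F5, and the two are separated by preparative chromatography on a chiral stationary phase; resolution replaces catalyst control.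

Step 10 (kinetic protonation). Most likely to go wrong: insufficient facial selectivity in the protonation at C4, or return to the conjugated thioester by proton transfer before the quench is complete. Fallback, setting out from 12 and rejoining at 19 (steps 8 to 12 are bypassed): 12 is opened with AlMe3/EtSH to the phenol thioester F6, which is silylated in the same flask (TBSOTf, 2,6-lutidine) to F7, the C4 epimer of 19; DBU in THF equilibrates C4 through the thioester enolate, 19 is separated by chromatography and recovered F7 is resubmitted. Equilibration with recycling replaces kinetic protonation, and ArB is already in place.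

Step 14 (intermolecular acyl coupling). Most likely to go wrong: slow transmetalation between a doubly flanked thioester and an ortho-substituted arylboronic acid, with protodeboronation and decarbonylation as competing processes. Fallback, setting out from 19 and 21 and rejoining at 22: iBu2AlH at −78 °C reduces 19 to the aldehyde F8; monovalent rhodium ([Rh(cod)OH]2, 1,4-dioxane/H2O, 40 °C) catalyses addition of 21 to give the carbinol F9 as either epimer; oxidation with DMP (1,1,1-triacetoxy-1,1-dihydro-1,2-benziodoxol-3(1H)-one) buffered with NaHCO3 gives 22.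

## Further compounds

F1 | step 16 | S-ethyl thioester of the opened ring A lactone of 23, ArA 2-hydroxyl as TBS ether, ArB pinacol boronate | CC1=C[C@@H](c2cc(C(=O)[C@H]4[C@@H](C=C(C)C[C@H]4c4ccc(O[Si](C)(C)C(C)(C)C)cc4O[Si](C)(C)C(C)(C)C)c4cc(B5OC(C)(C)C(C)(C)O5)c(O[Si](C)(C)C(C)(C)C)cc4O[Si](C)(C)C(C)(C)C)c(O[Si](C)(C)C(C)(C)C)cc2O[Si](C)(C)C(C)(C)C)[C@@H](C(=O)SCC)[C@H](c2ccc(O[Si](C)(C)C(C)(C)C)cc2O[Si](C)(C)C(C)(C)C)C1
F2 | step 16 | boronic acid corresponding to F1 | CC1=C[C@@H](c2cc(C(=O)[C@H]4[C@@H](C=C(C)C[C@H]4c4ccc(O[Si](C)(C)C(C)(C)C)cc4O[Si](C)(C)C(C)(C)C)c4cc(B(O)O)c(O[Si](C)(C)C(C)(C)C)cc4O[Si](C)(C)C(C)(C)C)c(O[Si](C)(C)C(C)(C)C)cc2O[Si](C)(C)C(C)(C)C)[C@@H](C(=O)SCC)[C@H](c2ccc(O[Si](C)(C)C(C)(C)C)cc2O[Si](C)(C)C(C)(C)C)C1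
F3 | step 16 | octakis(TBS) ether of 25 | CC1=C[C@H]2c3cc(c(O[Si](C)(C)C(C)(C)C)cc3O[Si](C)(C)C(C)(C)C)C(=O)[C@H]3[C@@H](C=C(C)C[C@H]3c3ccc(O[Si](C)(C)C(C)(C)C)cc3O[Si](C)(C)C(C)(C)C)c3cc(c(O[Si](C)(C)C(C)(C)C)cc3O[Si](C)(C)C(C)(C)C)C(=O)[C@H]2[C@H](c2ccc(O[Si](C)(C)C(C)(C)C)cc2O[Si](C)(C)C(C)(C)C)C1
F4 | step 7 | O-(2,2,2-trichloroacetimidate) of 11 | CC1=C[C@@H](OC(=N)C(Cl)(Cl)Cl)[C@@H](C(=O)Oc2ccc(Br)c(O[Si](C)(C)C(C)(C)C)c2)[C@H](c2ccc(O[Si](C)(C)C(C)(C)C)cc2O[Si](C)(C)C(C)(C)C)C1
F5 | step 6 | enantiomer of 11 | CC1=C[C@H](O)[C@H](C(=O)Oc2ccc(Br)c(O[Si](C)(C)C(C)(C)C)c2)[C@@H](c2ccc(O[Si](C)(C)C(C)(C)C)cc2O[Si](C)(C)C(C)(C)C)C1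
F6 | step 10 | S-ethyl 3β-[5-bromo-2-hydroxy-4-(TBSO)phenyl]-5α-[2,4-bis(TBSO)phenyl]-1-methylcyclohex-1-ene-4β-carbothioate | CC1=C[C@@H](c2cc(Br)c(O[Si](C)(C)C(C)(C)C)cc2O)[C@@H](C(=O)SCC)[C@H](c2ccc(O[Si](C)(C)C(C)(C)C)cc2O[Si](C)(C)C(C)(C)C)C1
F7 | step 10 | S-ethyl 3β-[5-bromo-2,4-bis(TBSO)phenyl]-5α-[2,4-bis(TBSO)phenyl]-1-methylcyclohex-1-ene-4β-carbothioate (C4 epimer of 19) | CC1=C[C@@H](c2cc(Br)c(O[Si](C)(C)C(C)(C)C)cc2O[Si](C)(C)C(C)(C)C)[C@@H](C(=O)SCC)[C@H](c2ccc(O[Si](C)(C)C(C)(C)C)cc2O[Si](C)(C)C(C)(C)C)C1
F8 | step 14 | 3β-[5-bromo-2,4-bis(TBSO)phenyl]-5α-[2,4-bis(TBSO)phenyl]-1-methylcyclohex-1-ene-4α-carbaldehyde | CC1=C[C@@H](c2cc(Br)c(O[Si](C)(C)C(C)(C)C)cc2O[Si](C)(C)C(C)(C)C)[C@H](C=O)[C@H](c2ccc(O[Si](C)(C)C(C)(C)C)cc2O[Si](C)(C)C(C)(C)C)C1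
F9 | step 14 | carbinol corresponding to 22 (CH(OH) in place of the ketone carbonyl, either epimer) | CC1=C[C@H]2c3cc(C(O)[C@H]4[C@@H](C=C(C)C[C@H]4c4ccc(O[Si](C)(C)C(C)(C)C)cc4O[Si](C)(C)C(C)(C)C)c4cc(Br)c(O[Si](C)(C)C(C)(C)C)cc4O[Si](C)(C)C(C)(C)C)c(O[Si](C)(C)C(C)(C)C)cc3OC(=O)[C@H]2[C@H](c2ccc(O[Si](C)(C)C(C)(C)C)cc2O[Si](C)(C)C(C)(C)C)C1
A1 | alternative 1 | seco compound: ring B as cis-fused C4/C5 lactone, ArA pinacol boronate, ketone on ring A C4 in place, seven methoxymethyl ethers | CC1=C[C@@H](c4cc(C(=O)[C@H]5[C@H](c6ccc(OCOC)cc6OCOC)CC(C)=C[C@H]5c5cc(B6OC(C)(C)C(C)(C)O6)c(OCOC)cc5OCOC)c(OCOC)cc4OCOC)[C@@H]2C(=O)Oc3cc(OCOC)ccc3[C@@H]2C1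
A2 | alternative 1 | heptakis(methoxymethyl) ether of the target with the ortho phenol of the ring B C5 aryl free | CC1=C[C@H]2c3cc(c(OCOC)cc3OCOC)C(=O)[C@H]3[C@@H](C=C(C)C[C@H]3c3ccc(OCOC)cc3O)c3cc(c(OCOC)cc3OCOC)C(=O)[C@H]2[C@H](c2ccc(OCOC)cc2OCOC)C1
A3 | alternative 2 | cis-bromohydrin: 1-aryl-2-bromo-5-methyl-3,7-diarylcyclohept-4-en-1-ol | CC1=C[C@@H](c2cc(Br)c(OCOC)cc2OCOC)[C@H](Br)[C@@](O)(c2ccc(O[Si](C)(C)C(C)(C)C)cc2OCOC)[C@H](c2ccc(OCOC)cc2OCOC)C1
A4 | alternative 2 | ring B aryl ketone with trans C3/C4 and cis C4/C5 | CC1=C[C@@H](c2cc(Br)c(OCOC)cc2OCOC)[C@H](C(=O)c2ccc(O[Si](C)(C)C(C)(C)C)cc2OCOC)[C@H](c2ccc(OCOC)cc2OCOC)C1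
A5 | alternative 3 | fourteen-membered macrolactone: ring A C4 carboxyl esterified with the ArB hydroxyl para to ring B C3 | CC1=C[C@H]2c3cc(c(O)cc3OCOC)C(=O)[C@H]3[C@@H](C=C(C)C[C@H]3c3ccc(OCOC)cc3OCOC)c3ccc(cc3OCOC)OC(=O)[C@H]2[C@H](c2ccc(OCOC)cc2OCOC)C1
A6 | alternative 3 | hexakis(methoxymethyl) ether of the target with both ketone-flanking phenols free | CC1=C[C@H]2c3cc(c(O)cc3OCOC)C(=O)[C@H]3[C@@H](C=C(C)C[C@H]3c3ccc(OCOC)cc3OCOC)c3cc(c(O)cc3OCOC)C(=O)[C@H]2[C@H](c2ccc(OCOC)cc2OCOC)C1
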